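All runs are calculated for an exercise; scatter was added.

The dusk flask had 28.6% of its J as L at 9.4 min, and the winter flask, charged with twice the J and the same E, had 27.2%. So the bench rule reads: at one charge of E and at this one time, about one share of J, as far as the two J charges of dusk and winter show. Spring has E and J in the dusk ratio, 3.00 to one, with J the limiting reagent, and used loosely the rule would hand spring the dusk share. But the rule holds E fixed, and spring carries 3.00 times the dusk E, so it stops working here.

| flask | J | E | time |
|---|---|---|---|
| dusk | 0.200 M | 0.600 M |  |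
| midnight | 0.120 M | 0.520 M |  |
| winter | 0.400 M | 0.600 M |  |
| dawn | 0.200 M | 0.300 M |  |
| spring | 0.600 M | 1.80 M | 9.4 min |

| run | time / min | [L] / M |
|---|---|---|
| dusk run | 0.42 | 0.0067 |
| dusk run | 1.3 | 0.0184 |
| dusk run | 2.4 | 0.0278 |
| dusk run | 3.8 | 0.0387 |
| dusk run | 5.5 | 0.0495 |
| dusk run | 7.3 | 0.0533 |
| dusk run | 9.4 | 0.0573 |
| midnight run | 0.42 | 0.0027 |
| midnight run | 1.3 | 0.0110 |
| midnight run | 2.4 | 0.0173 |
| midnight run | 3.8 | 0.0229 |
| midnight run | 5.5 | 0.0282 |
| midnight run | 7.3 | 0.0309 |
| midnight run | 9.4 | 0.0325 |
| winter run | 0.42 | 0.0116 |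
| winter run | 1.3 | 0.0336 |
| winter run | 2.4 | 0.0551 |
| winter run | 3.8 | 0.0753 |
| winter run | 5.5 | 0.0919 |
| winter run | 7.3 | 0.1016 |
| winter run | 9.4 | 0.1089 |
| dawn run | 0.42 | 0.0022 |
| dawn run | 1.3 | 0.0116 |
| dawn run | 2.4 | 0.0174 |
| dawn run | 3.8 | 0.0255 |
| dawn run | 5.5 | 0.0341 |
| dawn run | 7.3 | 0.0380 |
| dawn run | 9.4 | 0.0412 |

(standard deviation of a reading: 0.001 M)

- Overall: J + E -> L.
- Constant volume, constant temperature.
- A reading of a species includes what of it is bound.
- "The second partner" is E.
- An order is taken over about fifteen percent of the charge, up and down.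

* the power of [J] that the first rate follows, about the charge of the dusk run; measure it at two percent of J made into L (one fixed amount of L, the same in the runs compared)
* the power of [E] that the first rate follows, about the charge of the dusk run; measure it at two percent of J made into L
* L in the spring run at 9.4 min, as a share of the J charged

Dawn shows what E does. With the J of dusk and half its E, dawn had 20.6%, so going from dawn to dusk multiplied the share by 1.39, which is less than the 2.00 by which E grew. The share is bending, and we take the simplest bent curve: a ceiling times the E charge, over the E charge plus a knee charge. Dawn and dusk give both constants. The ceiling share, the share at this time that the curve climbs toward as E grows, is 47.0%. The knee, the E at which the curve stands at 0.5 of that ceiling, is 0.385 M. Spring's E is 4.68 knees, so our own reckoning gives spring 38.7% of its J as L at 9.4 min.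

The forecast gives orders of 1 in J and 0.7 in E, and 43% for spring, holding that “The stall looks kinetic, like catalyst loss or inhibition”. Its share is higher than ours by 4.3 percentage points.

The spring flask gives 36.3% of its J as L, and about the dusk charge the orders of the first rate come out at 1.1 in J and 0.67 in E.

    J + E → L (0.2766 M⁻¹ min⁻¹)
    J + E → G (0.1872 M⁻¹ min⁻¹)
    L → Oz (0.05862 min⁻¹)
    2 E ⇌ E2, settled at all times (2.120 M⁻¹)

The turning of L into Oz moves the readings by 13 times the scatter, root mean square. The spring share is 77.2% of the ceiling of 47.0%. Midnight, a run that did not enter the curve, has 0.520 M of E; the curve puts it at 27.0%, and its reading at 9.4 min is 27.1% of its J.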